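**Assumption:** Robustol has no stereocentres and the 22-membered ring is conformationally free, so the "single enantiomer" requirement holds trivially. The alkene geometries in **9** and **10** do not matter, because every C=C is hydrogenated in Step 9.

## Retrosynthetic overview
1. Robustol ⇐ H₂ then BBr₃ on a permethylated 22-membered macrocyclic triene.
2. The macrocycle ⇐ intramolecular McMurry coupling (ketyl-radical pinacol C–C bond, then deoxygenation) of a diaryl ether bearing two 7-carbon ω-formylalkenyl arms. This forms the central C7–C7′ bond and closes the ring last.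
3. The arms ⇐ double Heck reaction of hept-6-enal on a bis-aryl bromide, which ⇐ bis Ir-catalysed meta C–H borylation of the simple diaryl ether followed by bromodeboronation.
4. The diaryl ether ⇐ Cu-catalysed Ullmann coupling of 2-iodo-1,3-dimethoxybenzene with resorcinol, then methylation. Both arenes come from resorcinol, and the diaryl ether bond forms first.

## Route

**Step 1**
Reactants: **1** resorcinol
Product: **2** 1,3-dimethoxybenzene
Conditions: MeI (3 equiv), K₂CO₃, acetone, reflux
Reagents that add atoms: MeI, CI
Why: Williamson O-methylation protects both phenols as the methyl ethers needed for the later lithiation and borylation.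

**Step 2**
Reactants: **2**
Product: **3** 2-iodo-1,3-dimethoxybenzene
Conditions: n-BuLi, THF, 0 °C → rt, 6 h; then I₂, –78 °C → rt
Reagents that add atoms: I₂, II
Why: Directed ortho-metalation occurs at C2 between the two OMe groups, and the aryllithium is trapped with iodine.

**Step 3**
Reactants: **3** 2-iodo-1,3-dimethoxybenzene; **1** resorcinol (4 equiv)
Product: **4** 3-(2,6-dimethoxyphenoxy)phenol
Conditions: CuI (10 mol%), picolinic acid (20 mol%), K₃PO₄, DMSO, 90 °C
Reagents that add atoms: none
Why: Ullmann-type Cu/picolinate C–O coupling tolerates hindered ortho-disubstituted partners, and excess resorcinol limits double arylation.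

**Step 4**
Reactants: **4**
Product: **5** 1,3-dimethoxy-2-(3-methoxyphenoxy)benzene
Conditions: MeI, K₂CO₃, acetone, 50 °C
Reagents that add atoms: MeI, CI
Why: O-Methylation gives the fully protected diaryl ether core.

**Step 5**
Reactants: **5**
Product: **6** bis-Bpin diaryl ether (Bpin at C5 of the 3-methoxyphenyl ring and C4 of the 2,6-dimethoxyphenyl ring)
Conditions: B₂pin₂ (2.4 equiv), [Ir(cod)OMe]₂ (1.5 mol%), dtbpy (3 mol%), THF, 80 °C, 16 h
Reagents that add atoms: B₂pin₂, CC1(C)OB(OC1(C)C)B1OC(C)(C)C(C)(C)O1
Why: Ir-catalysed C–H borylation is sterically controlled, so it occurs only at the C–H flanked by two C–H neighbours on each ring. These are exactly the positions where the chain attaches in robustol.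

**Step 6**
Reactants: **6**
Product: **7** 5-bromo-1-(4-bromo-2,6-dimethoxyphenoxy)-3-methoxybenzene
Conditions: CuBr₂ (8 equiv), MeOH/H₂O/THF, 90 °C, sealed tube
Reagents that add atoms: CuBr₂, Br[Cu]Br
Why: Cu-mediated ipso-bromodeboronation of the aryl pinacol boronates converts both Bpin groups to Ar–Br.

**Step 7**
Reactants: **7**; **8** hept-6-enal (3 equiv)
Product: **9** bis-[(E)-7-oxohept-1-enyl] diaryl ether dialdehyde
Conditions: Pd₂(dba)₃ (2.5 mol%), P(t-Bu)₃·HBF₄ (10 mol%), Cy₂NMe, dioxane, 100 °C
Reagents that add atoms: none
Why: A double Mizoroki–Heck reaction installs two identical 7-carbon arms with E-selectivity, and the mild amine base leaves the aldehydes intact.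

**Step 8**
Reactants: **9**
Product: **10** permethylated 22-membered macrocyclic triene (new C=C as an E/Z mixture)
Conditions: TiCl₄ (8 equiv), Zn dust (16 equiv), pyridine (cat.), THF, reflux; substrate added by syringe pump over 16 h to ~2 mM
Reagents that add atoms: none
Why: This is a McMurry coupling. Low-valent Ti transfers an electron to each aldehyde to give ketyl radicals, which couple in a radical–radical pinacol C–C bond formation, and the Ti-pinacolate is then deoxygenated to the alkene. Slow addition favours intramolecular ring closure, the 14-carbon linker is completed in this single bond-forming step, and no stereocentre is created.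

**Step 9**
Reactants: **10**
Product: **11** permethylated saturated macrocycle (14 CH₂ chain)
Conditions: H₂ (3 atm), 10% Pd/C, EtOAc/MeOH, rt
Reagents that add atoms: none
Why: Catalytic hydrogenation reduces all three C=C bonds regardless of geometry, while the aryl methyl ethers and diaryl ether survive.

**Step 10**
Reactants: **11**
Product: **12** robustol
Conditions: BBr₃ (8 equiv), CH₂Cl₂, –78 °C → rt; MeOH/H₂O quench
Reagents that add atoms: none
Why: BBr₃ cleaves the three aryl methyl ethers (the diaryl ether and alkyl chain are unaffected) to give the three free phenols of the target.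

## Compound list
1 | resorcinol | Oc1cccc(O)c1 | starting material
2 | 1,3-dimethoxybenzene | COc1cccc(OC)c1 | intermediate
3 | 2-iodo-1,3-dimethoxybenzene | COc1cccc(OC)c1I | intermediate
4 | 3-(2,6-dimethoxyphenoxy)phenol | COc1cccc(OC)c1Oc1cccc(O)c1 | intermediate
5 | 1,3-dimethoxy-2-(3-methoxyphenoxy)benzene | COc1cccc(OC)c1Oc1cccc(OC)c1 | intermediate
6 | bis-Bpin diaryl ether | COc1cc(B2OC(C)(C)C(C)(C)O2)cc(OC)c1Oc1cc(OC)cc(B2OC(C)(C)C(C)(C)O2)c1 | intermediate
7 | bis-aryl bromide | COc1cc(Br)cc(OC)c1Oc1cc(OC)cc(Br)c1 | intermediate
8 | hept-6-enal | O=CCCCCC=C | starting material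
9 | dialdehyde (E,E) | COc1cc(/C=C/CCCCC=O)cc(OC)c1Oc1cc(OC)cc(/C=C/CCCCC=O)c1 | intermediate
10 | permethylated macrocyclic triene | COc1cc2cc(OC)c1Oc1cc(OC)cc(c1)C=CCCCCC=CCCCCC=C2 | intermediate
11 | permethylated saturated macrocycle | COc1cc2cc(OC)c1Oc1cc(OC)cc(c1)CCCCCCCCCCCCCC2 | intermediate
12 | robustol | Oc1cc2cc(c1)Oc1c(O)cc(cc1O)CCCCCCCCCCCCCC2 | target

## Totals
Total steps: 10. Longest linear sequence: 10 (resorcinol → 2 → 3 → 4 → 5 → 6 → 7 → 9 → 10 → 11 → 12).

## Three steps most likely to fail
1. **Step 8 (macrocyclic McMurry).** Oligomerisation or pinacol-only products could compete with ring closure. Fallback: change the ring-closing bond. Install 7-octenyl arms by B-alkyl Suzuki coupling of 9-BBN-hydroborated 1,7-octadiene with **7**, close the ring by RCM, then use the same Step 9 and Step 10.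
2. **Step 3 (Ullmann with the 2,6-dimethoxy aryl iodide).** Steric hindrance may stall the coupling. Fallback: use a different C–O bond construction, Cu-catalysed arylation of resorcinol or 3-methoxyphenol with a (2,6-dimethoxyphenyl)(mesityl)iodonium salt.
3. **Steps 5–6 (bis-borylation and CuBr₂ bromodeboronation).** The borylation may give mono/bis mixtures, and CuBr₂ may brominate the very electron-rich ring B. Fallback: avoid C–H functionalisation by Ullmann coupling of pre-halogenated partners, 4-bromo-2,6-dimethoxyphenol and 1-bromo-3-iodo-5-methoxybenzene, which gives bis-bromide **7** directly.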